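The E you read at the end of a run is a leftover: what G has given and X and L have not taken away.

    G → E (k1 = 0.10 /min)
    X + E ⇌ X.E (K2 = 4.4 /M, k2 = 41 /M/min)
    X → Q (k3 = 0.10 /min)
    L + E → L.E (k4 = 3.0 /M/min)

| flask | G | X | L | time | remark |
|---|---|---|---|---|---|
| ochre | 0.10 M | 0.110 M (fed, over 10.0 min) | 0.120 M | 10 min | all but X at the start; X goes in evenly over 10.0 min, the run ends at 10 min |
| red | 0.10 M | 0.110 M | 0.120 M | 10 min | everything together in a closed stirred flask, run for 10 min |
| violet | 0.10 M | 0.110 M | 0.120 M |  | a single well-mixed tank run continuously and read at steady state, 10 min in it on average |
| teal | 0.10 M | 0.110 M | 0.120 M (fed, over 10.0 min) | 10 min | all but L at the start; L goes in evenly over 10.0 min, the run ends at 10 min |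

- the set-up with the highest amount of E at the outlet or at the end, in percent of the G put in ("none" if the first two lie within 2 percentage points) (ochre / red / violet / teal / none)
- amount of E at the outlet or at the end, in percent of the G put in, ochre
- amount of E at the outlet or at the end, in percent of the G put in, red
- amount of E at the outlet or at the end, in percent of the G put in, violet
- amount of E at the outlet or at the end, in percent of the G put in, teal

- the stated concentrations are those of everything mixed, before any reaction; amounts are the same in each set-up
- the feed brings no volume worth counting
- run time (ochre): 10 min

Before you integrate anything, divide the drain by the source. Take the rate constant of L on E times the charge of L, and divide it by the rate constant of G; time drops out and you get N = 3.60, the drain number. It says that at full charge L takes a given E that many times faster than a given G turns into E, so E should stay a modest fraction of G.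

My own reckoning treats the drain as pseudo-first-order, with L fixed and X ignored. Two first-order steps in a row then leave 13.1 % of G as E in red after 10 min. Ochre gets the same figure, since X does not enter N. The violet tank turns half of G, and dividing that by one plus N gives 10.9 %. In teal, L averages half its charge over the run, so N becomes 1.80 and E comes to 25.3 %, the highest.

Is one number enough? No. It cannot separate red from ochre, yet at charge X holds 0.484 X.E per free E. L also falls as it works, so I expect red to come out above my figure.

The forecast names teal, with 16.3 % for ochre, 17.9 % for red, 13.1 % for violet and 23.7 % for teal, on the ground that “holding L back (teal) lets E build up most”. Its red and ochre stand above mine and apart from each other.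

The simulation gives 16.4 % for ochre, 18.1 % for red, 13.1 % for violet and 24.0 % for teal, so teal leads, as forecast. The drain is a part of what holds E down in violet, not the whole of it: with the step from L + E to L.E taken away, violet's E reads 41.0 % against 13.1 %. Read backwards, with X.E counted as drained, the 50.0 % of G that violet has turned, over its E, gives a working drain number of 2.82, lower than N, which was 3.60.

(The constants used here stand for no real mixture; the run is a simulation.)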